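**Plan**

- Retrosynthesis: the three silyl groups and the C7 configuration are adjusted last; the C4 methyl enol ether goes back to a ring C ketone; the C2–C3 bond of ring B is cut by carbene C–H insertion to an aryl vinyl diazo compound; C3–C3a is cut to an aryl aldehyde and a 2-iodo vinylogous ester; C7–C1′ to 3-phenylpropanal; the O1–CH2 enol ether to a 1,3-dione and a diol.
- Enabling feature: C2 (ether α-carbon of O1) and C3 (aryl- and vinyl-substituted, able to carry a carbene) are neighbours in ring B, and O1 sits on the C3a=C7a enol ether of ring C, so the carbene carbon and a C2–H bond are 1,5-related.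
- Forward: ring C comes from phloroglucinol by partial reduction, then ether formation, resolution, silylation, iodination, coupling with the aryl aldehyde and oxidation. The C7 side chain is added as a masked carbinol while the aryl ketone still activates C7–H. The diazo compound is then made and ring B closes in the key step.
- Endgame: O-methylation to the C4=C5 dienol ether, unmasking and oxidation of the side chain, C7 epimerisation by kinetic protonation, desilylation.
- Stereochemistry: C6 from a lipase resolution; C2 and C3 from the chiral dirhodium catalyst (cis by the insertion mechanism); C7 from protonation of the enolate anti to the C6 silyl ether; the carbinol centres of 11 and at C1′ are temporary.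

Key step: step 13

Remark: it is assumed that the lipase acylates the (S)-alcohol faster (the arm bearing the bulky alkoxy group acting as the large substituent); if this sense is reversed, the acetate fraction is used. The hand of Rh2(PTAD)4 (PTAD = (1-adamantyl)(phthalimido)acetate) is chosen so that the (2R,3S) ring B is formed.

**Route**

Step 1
Reactants: 1 phloroglucinol
Product: 2 5-hydroxycyclohexane-1,3-dione
Conditions: NaBH4, H2O, rt; acidic ion-exchange resin
Reagents that add atoms: none
Why: Hydride reduction of the triketo tautomer of the phloroglucinol anion should stop at the dihydro stage because the resulting 1,3-dione enolate resists further reduction (partial carbonyl reduction of a polyphenol).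

Step 2
Reactants: 2 5-hydroxycyclohexane-1,3-dione; 3 2-methylpropane-1,2-diol
Product: 4 racemic 5-hydroxy-3-(2-hydroxy-2-methylpropoxy)cyclohex-2-en-1-one
Conditions: PPTS (cat.), 3 (3 equiv), PhMe, 4 Å MS, 50 °C
Reagents that add atoms: none
Why: Acid-catalysed enol ether (vinylogous ester) formation of a cyclic 1,3-dione should engage only the primary hydroxyl of the diol, and the mild acid and temperature are chosen to avoid dehydration of the β-hydroxy dione to a resorcinol.

Step 3
Reactants: 4 racemic hydroxy vinylogous ester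
Product: 5 (R)-5-hydroxy-3-(2-hydroxy-2-methylpropoxy)cyclohex-2-en-1-one
Conditions: lipase PS (Burkholderia cepacia), vinyl acetate, tBuOMe, rt, stopped just past half conversion
Reagents that add atoms: none
Why: Lipase-catalysed kinetic resolution by enantioselective transesterification of the secondary alcohol should acylate the (S)-enantiomer and leave the (R)-alcohol, which fixes the future C6 centre; the tertiary hydroxyl is not acylated.

Step 4
Reactants: 5 (R)-diol
Product: 6 (R)-5-(tert-butyldimethylsilyloxy)-3-(2-hydroxy-2-methylpropoxy)cyclohex-2-en-1-one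
Conditions: TBSCl, imidazole, DMF, 0 °C → rt
Reagents that add atoms: tert-butyldimethylsilyl chloride, CC(C)(C)[Si](C)(C)Cl
Why: Silylation with a silyl chloride and imidazole should take the secondary hydroxyl and leave the hindered tertiary one (selective O-silylation).

Step 5
Reactants: 6 secondary silyl ether
Product: 7 (R)-5-(tert-butyldimethylsilyloxy)-3-[2-methyl-2-(triethylsilyloxy)propoxy]cyclohex-2-en-1-one
Conditions: TESOTf, 2,6-lutidine, CH2Cl2, −78 → 0 °C
Reagents that add atoms: triethylsilyl triflate, CC[Si](CC)(CC)OS(=O)(=O)C(F)(F)F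
Why: A silyl triflate with a hindered pyridine base silylates tertiary alcohols, so that no free O–H remains for the later carbene step (O-silylation).

Step 6
Reactants: 7 bis-silyl vinylogous ester
Product: 8 (R)-5-(tert-butyldimethylsilyloxy)-2-iodo-3-[2-methyl-2-(triethylsilyloxy)propoxy]cyclohex-2-en-1-one
Conditions: NIS, CH2Cl2, 0 °C → rt, dark
Reagents that add atoms: N-iodosuccinimide, O=C1CCC(=O)N1I
Why: The α-carbon of a vinylogous ester is the nucleophilic terminus of an enol ether and should be iodinated cleanly by an electrophilic iodine source (electrophilic α-iodination).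

Step 7
Reactants: 9 methyl 3-formyl-4-hydroxybenzoate
Product: 10 methyl 4-(tert-butyldimethylsilyloxy)-3-formylbenzoate
Conditions: TBSCl, imidazole, DMF, rt
Reagents that add atoms: tert-butyldimethylsilyl chloride, CC(C)(C)[Si](C)(C)Cl
Why: Phenol silylation removes the acidic O–H that would quench the organometallic, enolate and carbene steps (O-silylation).

Step 8
Reactants: 8 iodo vinylogous ester; 10 silylated aryl aldehyde
Product: 11 aryl(cyclohexenyl)carbinol as a mixture of carbinol epimers
Conditions: CrCl2 (4 equiv), NiCl2 (1 mol%), DMF, rt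
Reagents that add atoms: none
Why: In the Nozaki–Hiyama–Kishi reaction zerovalent nickel inserts into the alkenyl C–I bond, the alkenyl group passes to trivalent chromium and adds to the aldehyde only, leaving both esters and the vinylogous ester untouched; the new carbinol centre is not controlled because it is oxidised next.

Step 9
Reactants: 11 carbinol
Product: 12 aryl ketone (2-aroyl vinylogous ester)
Conditions: Dess–Martin periodinane, pyridine, CH2Cl2, 0 °C → rt
Reagents that add atoms: none
Why: Dess–Martin oxidation of the benzylic, allylic secondary alcohol is neutral and should not disturb the silyl ethers or the β-silyloxy ketone.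

Step 10
Reactants: 12 aryl ketone; 13 3-phenylpropanal
Product: 15 C7 aldol adduct capped as its allyl carbonate (6,7-trans; both C1′ epimers), via lithium aldolate 14 (not isolated)
Conditions: LiN(SiMe3)2 (1.05 equiv), THF, −78 °C; 13, −78 °C; then allyl chloroformate, −78 → −20 °C
Reagents that add atoms: allyl chloroformate, C=CCOC(=O)Cl
Why: C7–H is vinylogous to both the C4 ketone and the aroyl ketone, so its anion is a vinylogous β-diketonate and is far more stable than the C5 enolate; with C3a fully substituted the vinylogous aldol addition occurs at C7, the aldehyde approaching anti to the C6 silyl ether (6,7-trans), and in-situ capping as the carbonate blocks retro-aldol and keeps a free O–H away from the carbene (C1′ is uncontrolled and is oxidised later).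

Step 11
Reactants: 15 allyl carbonate ketone
Product: 16 N-(tert-butyldimethylsilyl)hydrazone of 15
Conditions: TBSNH–NHTBS, Sc(OTf)3 (1 mol%), CHCl3, rt → 40 °C
Reagents that add atoms: 1,2-bis(tert-butyldimethylsilyl)hydrazine, CC(C)(C)[Si](C)(C)NN[Si](C)(C)C(C)(C)C
Why: Scandium-triflate-catalysed condensation of the disilylhydrazine gives the N-silyl hydrazone without free hydrazine, which would displace the alkoxy group at C7a and close a pyrazole on this 2-acyl vinylogous ester; the bulky silylated nitrogen is a poor conjugate donor and the N-silyl hydrazone cannot cyclise.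

Step 12
Reactants: 16 N-silyl hydrazone
Product: 17 aryl vinyl diazo compound
Conditions: PhIF2, 2-chloropyridine, CH2Cl2, −78 → −20 °C; cold filtration through basic alumina, used at once
Reagents that add atoms: none
Why: Oxidation of N-silyl hydrazones with (difluoroiodo)benzene gives diazoalkanes at low temperature with loss of the silyl group as its fluoride, and the weak base buffers the HF so that the diazo group and the silyl ethers survive.

Step 13
Reactants: 17 aryl vinyl diazo compound
Product: 18 cis-2,3-disubstituted hexahydrobenzofuran-4-one (ring B closed)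
Conditions: Rh2(PTAD)4 (1 mol%, the enantiomer that gives the (2R,3S) ring B), CH2Cl2, −20 °C → rt, slow addition of 17
Reagents that add atoms: none
Why: Loss of N2 on the dirhodium tetracarboxylate gives an aryl vinyl (donor/donor) carbene at C3, and because C3 and O1 are cis across the C3a=C7a bond a C2–H bond of the O1–CH2 group lies 1,5 to the carbene carbon and is inserted through a hydride-transfer-like three-centre transition state that forms the C2–C3 bond. The closest known reaction type is the enantioselective intramolecular C–H insertion of donor/donor dirhodium carbenes into ether α-C–H bonds, which gives cis-2,3-disubstituted 2,3-dihydrobenzofurans. Ring B closes as a five-membered ring by 1,5-C–H insertion, with C3a=C7a as its endocyclic alkene. C3 is set by the carbene face left open by the chiral carboxylate ligands and C2 by which of the two C2–H bonds is delivered, and the concerted, stereoretentive bond formation places the aryl group and the C2 substituent cis. The step needs site selectivity, secured because C7 and its side chain are trans to C3 across C3a=C7a and no free O–H is present, and it needs catalyst control over the distant C6 and C7 centres.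

Step 14
Reactants: 18 ring B ketone
Product: 20 4-methoxy dienol ether (C4=C5 and C3a=C7a), via 4-methoxy oxocarbenium triflate 19 (not isolated)
Conditions: MeOTf, 2,6-di-tert-butyl-4-methylpyridine, CH2Cl2, 0 °C → rt; aq. NaHCO3 work-up
Reagents that add atoms: methyl triflate, COS(=O)(=O)C(F)(F)F
Why: O-Methylation of the vinylogous ester carbonyl, the only strongly nucleophilic oxygen, gives a 1,3-dialkoxyallyl cation from which the hindered base removes the accessible C5 proton and not the crowded tertiary C7–H, so the dienol ether forms without an enolate and without β-silyloxy elimination (O-alkylation then deprotonation).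

Step 15
Reactants: 20 dienol ether allyl carbonate
Product: 21 C1′ alcohol
Conditions: Pd(PPh3)4 (5 mol%), morpholine, THF, rt
Reagents that add atoms: none
Why: In this Tsuji–Trost-type deallylation zerovalent palladium ionises the allyl carbonate, CO2 is lost and morpholine captures the allyl group under neutral conditions that spare the acid-labile dienol ether and the silyl ethers.

Step 16
Reactants: 21 C1′ alcohol
Product: 22 7-epi ketone (acyl trans to the C6 silyl ether)
Conditions: Dess–Martin periodinane, pyridine, CH2Cl2, 0 °C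
Reagents that add atoms: none
Why: Buffered Dess–Martin oxidation converts both C1′ epimers into the one 3-phenylpropanoyl ketone and removes that temporary centre.

Step 17
Reactants: 22 7-epi ketone
Product: 24 (7S)-ketone with acyl cis to the C6 silyl ether, via lithium enolate 23 (not isolated)
Conditions: LiN(SiMe3)2 (1.1 equiv), THF, −78 °C; then AcOH in THF, −78 °C
Reagents that add atoms: none
Why: C7–H, α to the ketone and conjugated with the diene, is the most acidic proton, and kinetic protonation of the planar extended enolate at its α-carbon from the face opposite the C6 silyl ether should place the acyl group cis to it (7S), the low temperature holding back loss of the silyloxy group.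

Step 18
Reactants: 24 tris-silyl precursor
Product: 25 CNP0080427.1
Conditions: HF·pyridine, pyridine, THF, 0 °C → rt
Reagents that add atoms: none
Why: Pyridine-buffered HF cleaves the aryl and secondary tert-butyldimethylsilyl ethers and the tertiary triethylsilyl ether under conditions mild enough for the methyl dienol ether and the β-hydroxy ketone (fluoride desilylation), leaving all four stereocentres untouched.

**Compound list**

1 | phloroglucinol | Oc1cc(O)cc(O)c1 | starting material
2 | 5-hydroxycyclohexane-1,3-dione | O=C1CC(O)CC(=O)C1 | intermediate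
3 | 2-methylpropane-1,2-diol | CC(C)(O)CO | starting material
4 | (±)-5-hydroxy-3-(2-hydroxy-2-methylpropoxy)cyclohex-2-en-1-one | O=C1C=C(OCC(C)(C)O)CC(O)C1 | intermediate
5 | (R)-5-hydroxy-3-(2-hydroxy-2-methylpropoxy)cyclohex-2-en-1-one | O=C1C=C(OCC(C)(C)O)C[C@@H](O)C1 | intermediate
6 | (R)-5-(tert-butyldimethylsilyloxy)-3-(2-hydroxy-2-methylpropoxy)cyclohex-2-en-1-one | O=C1C=C(OCC(C)(C)O)C[C@@H](O[Si](C)(C)C(C)(C)C)C1 | intermediate
7 | (R)-5-(tert-butyldimethylsilyloxy)-3-[2-methyl-2-(triethylsilyloxy)propoxy]cyclohex-2-en-1-one | O=C1C=C(OCC(C)(C)O[Si](CC)(CC)CC)C[C@@H](O[Si](C)(C)C(C)(C)C)C1 | intermediate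
8 | (R)-5-(tert-butyldimethylsilyloxy)-2-iodo-3-[2-methyl-2-(triethylsilyloxy)propoxy]cyclohex-2-en-1-one | O=C1C(I)=C(OCC(C)(C)O[Si](CC)(CC)CC)C[C@@H](O[Si](C)(C)C(C)(C)C)C1 | intermediate
9 | methyl 3-formyl-4-hydroxybenzoate | COC(=O)c1ccc(O)c(C=O)c1 | starting material
10 | methyl 4-(tert-butyldimethylsilyloxy)-3-formylbenzoate | COC(=O)c1ccc(O[Si](C)(C)C(C)(C)C)c(C=O)c1 | intermediate
11 | methyl 4-(tert-butyldimethylsilyloxy)-3-{hydroxy[(4R)-4-(tert-butyldimethylsilyloxy)-2-[2-methyl-2-(triethylsilyloxy)propoxy]-6-oxocyclohex-1-en-1-yl]methyl}benzoate (both carbinol epimers) | COC(=O)c1ccc(O[Si](C)(C)C(C)(C)C)c(C(O)C2=C(OCC(C)(C)O[Si](CC)(CC)CC)C[C@@H](O[Si](C)(C)C(C)(C)C)CC2=O)c1 | intermediate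
12 | methyl 4-(tert-butyldimethylsilyloxy)-3-{[(4R)-4-(tert-butyldimethylsilyloxy)-2-[2-methyl-2-(triethylsilyloxy)propoxy]-6-oxocyclohex-1-en-1-yl]carbonyl}benzoate | COC(=O)c1ccc(O[Si](C)(C)C(C)(C)C)c(C(=O)C2=C(OCC(C)(C)O[Si](CC)(CC)CC)C[C@@H](O[Si](C)(C)C(C)(C)C)CC2=O)c1 | intermediate
13 | 3-phenylpropanal | O=CCCc1ccccc1 | starting material
14 | lithium alkoxide of the C7 aldol adduct of 12 and 13 (3R,4S in the cyclohexenyl ring; C1′ unassigned) | COC(=O)c1ccc(O[Si](C)(C)C(C)(C)C)c(C(=O)C2=C(OCC(C)(C)O[Si](CC)(CC)CC)[C@H](C([O-])CCc3ccccc3)[C@@H](O[Si](C)(C)C(C)(C)C)CC2=O)c1.[Li+] | intermediate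
15 | methyl 3-{[(3R,4S)-3-[1-(allyloxycarbonyloxy)-3-phenylpropyl]-4-(tert-butyldimethylsilyloxy)-2-[2-methyl-2-(triethylsilyloxy)propoxy]-6-oxocyclohex-1-en-1-yl]carbonyl}-4-(tert-butyldimethylsilyloxy)benzoate (both C1′ epimers) | COC(=O)c1ccc(O[Si](C)(C)C(C)(C)C)c(C(=O)C2=C(OCC(C)(C)O[Si](CC)(CC)CC)[C@H](C(OC(=O)OCC=C)CCc3ccccc3)[C@@H](O[Si](C)(C)C(C)(C)C)CC2=O)c1 | intermediate
16 | N-(tert-butyldimethylsilyl)hydrazone of 15 at the aryl ketone | COC(=O)c1ccc(O[Si](C)(C)C(C)(C)C)c(C(=NN[Si](C)(C)C(C)(C)C)C2=C(OCC(C)(C)O[Si](CC)(CC)CC)[C@H](C(OC(=O)OCC=C)CCc3ccccc3)[C@@H](O[Si](C)(C)C(C)(C)C)CC2=O)c1 | intermediate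
17 | methyl 3-{diazo[(3R,4S)-3-[1-(allyloxycarbonyloxy)-3-phenylpropyl]-4-(tert-butyldimethylsilyloxy)-2-[2-methyl-2-(triethylsilyloxy)propoxy]-6-oxocyclohex-1-en-1-yl]methyl}-4-(tert-butyldimethylsilyloxy)benzoate | COC(=O)c1ccc(O[Si](C)(C)C(C)(C)C)c(C(=[N+]=[N-])C2=C(OCC(C)(C)O[Si](CC)(CC)CC)[C@H](C(OC(=O)OCC=C)CCc3ccccc3)[C@@H](O[Si](C)(C)C(C)(C)C)CC2=O)c1 | intermediate
18 | methyl 3-[(2R,3S,6S,7R)-7-[1-(allyloxycarbonyloxy)-3-phenylpropyl]-6-(tert-butyldimethylsilyloxy)-4-oxo-2-[2-(triethylsilyloxy)propan-2-yl]-2,3,4,5,6,7-hexahydro-1-benzofuran-3-yl]-4-(tert-butyldimethylsilyloxy)benzoate | COC(=O)c1ccc(O[Si](C)(C)C(C)(C)C)c([C@H]2C3=C(O[C@H]2C(C)(C)O[Si](CC)(CC)CC)[C@H](C(OC(=O)OCC=C)CCc4ccccc4)[C@@H](O[Si](C)(C)C(C)(C)C)CC3=O)c1 | intermediate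
19 | 4-methoxy oxocarbenium (1,3-dialkoxyallyl cation) triflate derived from 18 | COC(=O)c1ccc(O[Si](C)(C)C(C)(C)C)c([C@H]2C3=C(O[C@H]2C(C)(C)O[Si](CC)(CC)CC)[C@H](C(OC(=O)OCC=C)CCc4ccccc4)[C@@H](O[Si](C)(C)C(C)(C)C)CC3=[O+]C)c1.[O-]S(=O)(=O)C(F)(F)F | intermediate
20 | methyl 3-[(2R,3S,6S,7R)-7-[1-(allyloxycarbonyloxy)-3-phenylpropyl]-6-(tert-butyldimethylsilyloxy)-4-methoxy-2-[2-(triethylsilyloxy)propan-2-yl]-2,3,6,7-tetrahydro-1-benzofuran-3-yl]-4-(tert-butyldimethylsilyloxy)benzoate | COC(=O)c1ccc(O[Si](C)(C)C(C)(C)C)c([C@H]2C3=C(O[C@H]2C(C)(C)O[Si](CC)(CC)CC)[C@H](C(OC(=O)OCC=C)CCc4ccccc4)[C@@H](O[Si](C)(C)C(C)(C)C)C=C3OC)c1 | intermediate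
21 | methyl 4-(tert-butyldimethylsilyloxy)-3-[(2R,3S,6S,7R)-6-(tert-butyldimethylsilyloxy)-7-(1-hydroxy-3-phenylpropyl)-4-methoxy-2-[2-(triethylsilyloxy)propan-2-yl]-2,3,6,7-tetrahydro-1-benzofuran-3-yl]benzoate (both C1′ epimers) | COC(=O)c1ccc(O[Si](C)(C)C(C)(C)C)c([C@H]2C3=C(O[C@H]2C(C)(C)O[Si](CC)(CC)CC)[C@H](C(O)CCc4ccccc4)[C@@H](O[Si](C)(C)C(C)(C)C)C=C3OC)c1 | intermediate
22 | methyl 4-(tert-butyldimethylsilyloxy)-3-[(2R,3S,6S,7R)-6-(tert-butyldimethylsilyloxy)-4-methoxy-7-(3-phenylpropanoyl)-2-[2-(triethylsilyloxy)propan-2-yl]-2,3,6,7-tetrahydro-1-benzofuran-3-yl]benzoate | COC(=O)c1ccc(O[Si](C)(C)C(C)(C)C)c([C@H]2C3=C(O[C@H]2C(C)(C)O[Si](CC)(CC)CC)[C@H](C(=O)CCc4ccccc4)[C@@H](O[Si](C)(C)C(C)(C)C)C=C3OC)c1 | intermediate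
23 | lithium enolate of 22 (C7=C1′, conjugated with the ring C diene) | COC(=O)c1ccc(O[Si](C)(C)C(C)(C)C)c([C@H]2C3=C(O[C@H]2C(C)(C)O[Si](CC)(CC)CC)C(=C([O-])CCc4ccccc4)[C@@H](O[Si](C)(C)C(C)(C)C)C=C3OC)c1.[Li+] | intermediate
24 | methyl 4-(tert-butyldimethylsilyloxy)-3-[(2R,3S,6S,7S)-6-(tert-butyldimethylsilyloxy)-4-methoxy-7-(3-phenylpropanoyl)-2-[2-(triethylsilyloxy)propan-2-yl]-2,3,6,7-tetrahydro-1-benzofuran-3-yl]benzoate | COC(=O)c1ccc(O[Si](C)(C)C(C)(C)C)c([C@H]2C3=C(O[C@H]2C(C)(C)O[Si](CC)(CC)CC)[C@@H](C(=O)CCc4ccccc4)[C@@H](O[Si](C)(C)C(C)(C)C)C=C3OC)c1 | intermediate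
25 | methyl 4-hydroxy-3-[(2R,3S,6S,7S)-6-hydroxy-2-(2-hydroxypropan-2-yl)-4-methoxy-7-(3-phenylpropanoyl)-2,3,6,7-tetrahydro-1-benzofuran-3-yl]benzoate (CNP0080427.1) | COC(=O)c1ccc(O)c([C@H]2C3=C(O[C@H]2C(C)(C)O)[C@@H](C(=O)CCc2ccccc2)[C@@H](O)C=C3OC)c1 | target

**Count and risks**

Total steps: 18. Longest linear sequence: 17 (steps 1–6 and 8–18; step 7 is the side branch).

Steps most likely to fail:

- Step 11. The condensation at the crowded aryl ketone may be too slow, or the nitrogen reagent may attack the electrophilic C7a of the 2-acyl vinylogous ester with loss of the alkoxy group. Fallback: ketone 15 is condensed with 2,4,6-triisopropylbenzenesulfonyl hydrazide (THF, MeOH, rt) to the sulfonyl hydrazone F1. Its lithium salt (LiOtBu, THF) should fragment at 25–40 °C in a Bamford–Stevens reaction, giving diazo compound 17 directly and bypassing 16 and the oxidation.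

- Step 13. The C2–H bonds are poorly hydridic, because O1 belongs to a vinylogous ester and the neighbouring carbon is fully substituted and carries a silyl ether. Azine formation or electrocyclisation of the vinyl diazo unit may therefore outrun insertion, and the ring C centres may erode catalyst control. Fallback: the C–H bond is made allylic.
  - Ketone 12 undergoes alkoxide exchange at C7a by addition–elimination with 2-methylprop-2-en-1-ol (cat. NaH, THF, 0 °C) to give the methallyl ether ketone F2.
  - The sequence of steps 10–12 then gives the aldol carbonate F3, the N-silyl hydrazone F4 and the diazo compound F5.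
  - Insertion with the same dirhodium catalyst (of the hand that delivers the (2R,3S) product) into the allylic, ether-activated C2–H bond should give the 2-isopropenyl ring B ketone F6.
  - Mukaiyama hydration (Mn(dpm)3, PhSiH3, O2, iPrOH), selective for the 1,1-disubstituted alkene over the allyl carbonate, gives the tertiary alcohol F7.
  - Silylation with TESOTf and 2,6-lutidine returns to 18.

- Step 17. The extended enolate may expel the C6 silyloxy group, which aromatises ring C, and deprotonation at C2′ or poor facial selectivity may leave the 7-epimer. Fallback: ketone 22 is enolised without a strong base (TMSOTf, Et3N, CH2Cl2, −78 °C) to the trimethylsilyl trienol ether F8. This is cleaved at −78 °C with acetic-acid-buffered Bu4NF, so that the enolate is protonated as soon as it forms, giving 24.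

Further compounds
F1 | step 11 | 2,4,6-triisopropylbenzenesulfonyl hydrazone of 15 at the aryl ketone | COC(=O)c1ccc(O[Si](C)(C)C(C)(C)C)c(C(=NNS(=O)(=O)c5c(C(C)C)cc(C(C)C)cc5C(C)C)C2=C(OCC(C)(C)O[Si](CC)(CC)CC)[C@H](C(OC(=O)OCC=C)CCc3ccccc3)[C@@H](O[Si](C)(C)C(C)(C)C)CC2=O)c1
F2 | step 13 | methyl 4-(tert-butyldimethylsilyloxy)-3-{[(4R)-4-(tert-butyldimethylsilyloxy)-2-(2-methylprop-2-enyloxy)-6-oxocyclohex-1-en-1-yl]carbonyl}benzoate | COC(=O)c1ccc(O[Si](C)(C)C(C)(C)C)c(C(=O)C2=C(OCC(C)=C)C[C@@H](O[Si](C)(C)C(C)(C)C)CC2=O)c1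
F3 | step 13 | methyl 3-{[(3R,4S)-3-[1-(allyloxycarbonyloxy)-3-phenylpropyl]-4-(tert-butyldimethylsilyloxy)-2-(2-methylprop-2-enyloxy)-6-oxocyclohex-1-en-1-yl]carbonyl}-4-(tert-butyldimethylsilyloxy)benzoate (both C1′ epimers) | COC(=O)c1ccc(O[Si](C)(C)C(C)(C)C)c(C(=O)C2=C(OCC(C)=C)[C@H](C(OC(=O)OCC=C)CCc3ccccc3)[C@@H](O[Si](C)(C)C(C)(C)C)CC2=O)c1
F4 | step 13 | N-(tert-butyldimethylsilyl)hydrazone of F3 at the aryl ketone | COC(=O)c1ccc(O[Si](C)(C)C(C)(C)C)c(C(=NN[Si](C)(C)C(C)(C)C)C2=C(OCC(C)=C)[C@H](C(OC(=O)OCC=C)CCc3ccccc3)[C@@H](O[Si](C)(C)C(C)(C)C)CC2=O)c1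
F5 | step 13 | methyl 3-{diazo[(3R,4S)-3-[1-(allyloxycarbonyloxy)-3-phenylpropyl]-4-(tert-butyldimethylsilyloxy)-2-(2-methylprop-2-enyloxy)-6-oxocyclohex-1-en-1-yl]methyl}-4-(tert-butyldimethylsilyloxy)benzoate | COC(=O)c1ccc(O[Si](C)(C)C(C)(C)C)c(C(=[N+]=[N-])C2=C(OCC(C)=C)[C@H](C(OC(=O)OCC=C)CCc3ccccc3)[C@@H](O[Si](C)(C)C(C)(C)C)CC2=O)c1
F6 | step 13 | methyl 3-[(2R,3S,6S,7R)-7-[1-(allyloxycarbonyloxy)-3-phenylpropyl]-6-(tert-butyldimethylsilyloxy)-4-oxo-2-(prop-1-en-2-yl)-2,3,4,5,6,7-hexahydro-1-benzofuran-3-yl]-4-(tert-butyldimethylsilyloxy)benzoate | COC(=O)c1ccc(O[Si](C)(C)C(C)(C)C)c([C@H]2C3=C(O[C@H]2C(C)=C)[C@H](C(OC(=O)OCC=C)CCc4ccccc4)[C@@H](O[Si](C)(C)C(C)(C)C)CC3=O)c1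
F7 | step 13 | methyl 3-[(2R,3S,6S,7R)-7-[1-(allyloxycarbonyloxy)-3-phenylpropyl]-6-(tert-butyldimethylsilyloxy)-2-(2-hydroxypropan-2-yl)-4-oxo-2,3,4,5,6,7-hexahydro-1-benzofuran-3-yl]-4-(tert-butyldimethylsilyloxy)benzoate | COC(=O)c1ccc(O[Si](C)(C)C(C)(C)C)c([C@H]2C3=C(O[C@H]2C(C)(C)O)[C@H](C(OC(=O)OCC=C)CCc4ccccc4)[C@@H](O[Si](C)(C)C(C)(C)C)CC3=O)c1
F8 | step 17 | trimethylsilyl trienol ether of 22 (C7=C1′) | COC(=O)c1ccc(O[Si](C)(C)C(C)(C)C)c([C@H]2C3=C(O[C@H]2C(C)(C)O[Si](CC)(CC)CC)C(=C(O[Si](C)(C)C)CCc4ccccc4)[C@@H](O[Si](C)(C)C(C)(C)C)C=C3OC)c1
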